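## Analysis of the target

Barbatolic acid (20) consists of two pentasubstituted benzene rings joined by one ester bridge, ring A C1–C(=O)–O–CH2–ring B C6. Ring A is a 3-formyl-2,4-dihydroxy-6-methylbenzoyl unit, and ring B is a 3-formyl-2,4-dihydroxybenzoic acid whose C6 carries the CH2O group. There is no stereocentre and no ring fusion, so the problem is one of substitution pattern and functional-group compatibility. The sensitive groups are the two salicylaldehyde-type formyl groups at C3 of each ring, the four phenols, the free beta-resorcylic acid of ring B (which loses CO2 easily under acid or heat) and the benzylic ester. Two features make the synthesis hard. The ring A carboxyl is flanked by the C2 hydroxyl and the C6 methyl, so attack at its carbonyl carbon is slow. The ring B CH2O group sits ortho to the C1 carboxyl, so any free hydroxymethyl benzoate on the way can close to a five-membered lactone. A third difficulty is regiochemical: C3 and C5 are both open on each ring, and the formyl groups must enter at C3. The strategy rests on ring A without its formyl group: carboxyl carbon on C1, oxygen on C2 and C4 and methyl on C6 is the orsellinate pattern, in which ring atoms C1 to C6 are the folded chain atoms C2 to C7 of a 3,5,7-trioxooctanoate ester. Because the ester oxygen of that chain can be the ring B benzylic oxygen from the start, ring A and its hindered ester both come from one open-chain precursor by forming the single bond C1–C6.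

## Retrosynthetic reasoning

**20 to 19.** Only the O–C(CH3)3 bond of the ring B ester is cut. The ring B carboxyl stays masked to the end because a free beta-resorcylic acid would not survive the bases used earlier and would complicate the formylation. The forward reaction is an acidolysis that must spare the benzylic ester and the two aldehydes.

**19 to 18.** The two aryl–CHO bonds at C3 of ring A and C3 of ring B are cut together. The aldehydes are the most fragile groups, so they enter late. Both C3 positions have the same environment (between two hydroxyls of a hydrogen-bonded salicylate), so one operation can serve both. Ring A cannot be formylated earlier because it does not exist before the key step. The forward reaction must place one formyl group on each ring, at C3 and not at C5.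

**18 to 17.** The two ring B phenols are covered again as methoxymethyl ethers. Ring B needs them for a lateral metalation and a ketene capture, in which free phenols would compete. The forward reaction is an acetal cleavage mild enough to leave the tert-butyl ester in place.

**17 to 15 (key disconnection).** Ring A is opened at its C1–C6 bond and the lost dehydration is reversed, which unfolds the orsellinate into the open-chain triketo ester 15 by way of the aldol adduct 16. The cut is made here and not at the ester C–O bond because an ester disconnection would call for attack at a di-ortho-substituted carbonyl, or for a leaving group on the ring B benzylic carbon next to an ester. Cutting C1–C6 turns the hindered aryl ester into an ordinary beta-keto ester. The gain is that ring A, its substitution pattern and its ester bond come from one precursor. The forward reaction has to make the chain C2 carbanion add to the C7 ketone and not to the ester carbonyl.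

**15 to 7 and 13.** The acyl C–O bond of the beta-keto ester is cut. The acyl half is the acylketene 14, released from diketo-dioxinone 7 by cycloreversion of its dioxinone ring. The other half is the ring B benzylic alcohol 13. Ketene addition needs neither activating agent nor base, and no free polyketo acid is handled. The forward reaction must capture 14 faster than 14 condenses with itself and faster than 13 lactonizes.

**7 to 4 and 5, then 4 to 1 and 2.** Two C–C bonds of the chain are cut, C6–C7 and C4–C5 in the numbering of 15. Dioxinone 1 supplies chain C1 to C4, acetyl chloride 2 supplies C5 and C6, and N-methoxy-N-methylacetamide 5 supplies C7 and C8. Both bonds are made by acylating a carbanion at the far end of the dioxinone side chain (dienolate 3, then dianion 6). The dioxinone ring keeps the future ester carbonyl masked throughout.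

**13 to 10, 9 and 8.** The benzylic C–O bond at ring B C6 is cut back to the methyl group of an orsellinate, through the benzylic lithium compound 11 and the boronate 12. Orsellinic acid 8 already holds every carbon of ring B, and its methyl group is ortho to the ester and therefore laterally acidic. The tert-butyl ester of 9 and 10 is chosen because it is a poor acyl donor, which holds back lactonization of 13, and because it survives amide bases and carbonate. The methoxymethyl ethers of 10 survive the same bases and the thermolysis. Ester 9 is made from 8 by alkylation at the carboxylate oxygen, so the hindered carbonyl is not attacked.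

## Alternatives that were turned down

**Alternative 1:** The strategic disconnection is the pair of aryl–CHO bonds at C3 of both rings. It leaves the bis-orsellinate tetraphenol A2 (the same structure as 18), which would be assembled from two orsellinic acid halves by a conventional ester synthesis. In the forward key step A2 is treated with MgCl2, Et3N and paraformaldehyde to give barbatolic acid tert-butyl ester A1 (the same structure as 19).
- For it: both rings come from one commercial acid, no ring is built, and the step count is the lowest of all the options.
- Against it: the whole strategy then depends on a twofold substitution on the most advanced intermediate. The ester must also be made either by displacement at a ring B benzylic carbon next to an ester, where lactonization competes, or with a ring A acid whose phenols compete.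
- Comparison: Alternative 1 is stronger on step economy. The chosen route ends with the same formylation, so the two are equal on that risk. What the chosen strategy offers in its place is an ester bond formed from a neutral alcohol and a ketene, with no base, no leaving group on the benzylic carbon and no phenol competition, and a ring A built from small acyl units.

**Alternative 2:** The ring A C1–C(=O) bond and the C(=O)–O bond are cut together. The three components are aryl iodide A4, carbon monoxide and the ring B benzylic alcohol (the same compound as 13). The forward key step uses Pd(OAc)2, 4,5-bis(diphenylphosphino)-9,9-dimethylxanthene and Et3N under CO and gives the fully protected ester A3.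
- For it: the route is convergent. The ring A formyl group is placed before the coupling by metalation between two methoxymethyl ethers, so its regiochemistry is secure, which the chosen route cannot claim. No hindered acid is activated.
- Against it: oxidative addition of zerovalent palladium into an electron-rich iodide flanked by an ether and a methyl group is slow. The acylpalladium species has the same two ortho neighbours, so its alcoholysis is slow too. Meanwhile the amine base and heat give the hydroxymethyl benzoate time to lactonize, and the aldehyde on A4 can decarbonylate. A4 needs several steps of its own, and ring B still has to be formylated afterwards.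
- Comparison: the chosen strategy needs no metal and no gas. Its bond-forming event takes place at an unhindered ketene carbon.

**Alternative 3:** Ring B is cut at C1–C2 and C5–C6. Diene A7 supplies C2 to C5 and ynoate A6, which already carries the ring A ester, supplies C1 and C6. Thermal cycloaddition and loss of methanol would give salicylate A5.
- For it: the ring B CH2O group is acylated before ring B exists, so no free hydroxymethyl benzoate ever appears. On this point it is stronger than the chosen route. The regiochemistry of the cycloaddition follows from the ynoate ester, and the ring A formyl group is already present.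
- Against it: the fully substituted, formylated ring A acid has to be made and esterified first, which brings back the hindered-acid problem. The aldehyde of A6 is exposed to a nucleophilic silyl ketene acetal. The alkyne has only one activating group, so the cycloaddition needs heat that a moisture-sensitive diene tolerates poorly. Ring B must still be formylated late.
- Comparison: both strategies build one ring from acyclic material. The chosen one does it by an intramolecular aldol reaction under carbonate with a single six-membered path, reaches its cyclization precursor in fewer steps and never has to make the ring A acid.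

Key step: step 7

Remark on the chemistry: triketo ester 15 is assumed to be a keto–enol mixture that is used crude. The two stereocentres of 16 are transient and of no consequence.

## Route

**Step 1**
Reactants: 1 2,2,6-trimethyl-4H-1,3-dioxin-4-one; 2 acetyl chloride
Product: 4 2,2-dimethyl-6-(2-oxopropyl)-4H-1,3-dioxin-4-one, via lithium dienolate 3 (not isolated)
Conditions: LiN(SiMe3)2, THF, −78 °C; then 2 (0.5 equiv relative to 3), −78 °C; 1 M HCl
Reagents that add atoms: none
Why: Kinetic deprotonation of the C6 methyl group gives the vinylogous enolate 3, which is acylated at its terminal carbon (vinylogous Claisen-type C-acylation). Dienolate 3 is used in twofold excess because product 4 is more acidic than 1.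

**Step 2**
Reactants: 4 2,2-dimethyl-6-(2-oxopropyl)-4H-1,3-dioxin-4-one; 5 N-methoxy-N-methylacetamide
Product: 7 6-(2,4-dioxopentyl)-2,2-dimethyl-4H-1,3-dioxin-4-one, via dilithium dianion 6 (not isolated)
Conditions: LiN(i-Pr)2 (2.2 equiv), THF, −78 to −40 °C; then 5, −78 to −20 °C; 1 M HCl, 0 °C
Reagents that add atoms: none
Why: Two equivalents of amide base give dianion 6, whose last-formed terminal carbanion is the more nucleophilic site (dianion acylation with a Weinreb amide). The amide adds once and its chelated adduct holds until the quench, so the acidic product is never exposed to the dianion.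

**Step 3**
Reactants: 8 orsellinic acid (2,4-dihydroxy-6-methylbenzoic acid)
Product: 9 tert-butyl 2,4-dihydroxy-6-methylbenzoate
Conditions: O-tert-butyl-N,N'-diisopropylisourea (3 equiv), CH2Cl2, rt
Reagents that add atoms: O-tert-butyl-N,N'-diisopropylisourea, CC(C)NC(=NC(C)C)OC(C)(C)C
Why: The carboxylic acid protonates the isourea and its carboxylate takes up the tert-butyl group within the ion pair (isourea O-alkylation). The bond forms at the carboxylate oxygen, so the two ortho substituents do not matter. The phenols are too weakly acidic to react, and room temperature avoids decarboxylation.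

**Step 4**
Reactants: 9 tert-butyl 2,4-dihydroxy-6-methylbenzoate
Product: 10 tert-butyl 2,4-bis(methoxymethoxy)-6-methylbenzoate
Conditions: NaH (2.5 equiv), MeOCH2Cl (2.5 equiv), DMF, 0 °C to rt
Reagents that add atoms: chloromethyl methyl ether, COCCl
Why: Williamson-type O-alkylation of both sodium phenoxides. NaH is used because the C2 hydroxyl is hydrogen-bonded to the ester and is sluggish with amine bases.

**Step 5**
Reactants: 10 tert-butyl 2,4-bis(methoxymethoxy)-6-methylbenzoate
Product: 13 tert-butyl 6-(hydroxymethyl)-2,4-bis(methoxymethoxy)benzoate, via benzylic lithium compound 11 (not isolated), via dimethyl benzylboronate 12 (not isolated)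
Conditions: LiN(i-Pr)2 (1.2 equiv), THF, −78 °C; B(OMe)3, −78 to 0 °C; AcOH, then 30% aq. H2O2, 0 °C to rt
Reagents that add atoms: hydrogen peroxide, OO
Why: Lateral lithiation of the ortho-toluate gives the ester-stabilized benzylic anion 11, and the tert-butyl ester resists self-condensation. C-borylation restores the arene, and the shift of the benzyl group from boron to oxygen with H2O2 installs the hydroxyl (organolithium borylation–oxidation). The oxidation is buffered with AcOH so that no alkoxide sits next to the ester, which holds back closure to the five-membered lactone.

**Step 6**
Reactants: 7 6-(2,4-dioxopentyl)-2,2-dimethyl-4H-1,3-dioxin-4-one; 13 tert-butyl 6-(hydroxymethyl)-2,4-bis(methoxymethoxy)benzoate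
Product: 15 tert-butyl 2,4-bis(methoxymethoxy)-6-[(3,5,7-trioxooctanoyl)oxymethyl]benzoate, via acylketene 14 (not isolated)
Conditions: 7 (1.2 equiv), toluene, 110 °C; evaporation, crude product used directly
Reagents that add atoms: none
Why: Retro-[4+2] cycloreversion of the dioxinone ring of 7 expels acetone and leaves acylketene 14. Its unhindered ketene carbon is captured at once by the primary benzylic hydroxyl of 13 (dioxinone thermolysis with alcohol trapping). No base is present, so 13 stays a neutral alcohol and its hindered tert-butyl ester should not lactonize before the acylation is complete.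

**Step 7**
Reactants: 15 tert-butyl 2,4-bis(methoxymethoxy)-6-[(3,5,7-trioxooctanoyl)oxymethyl]benzoate
Product: 17 tert-butyl 6-[(2,4-dihydroxy-6-methylbenzoyl)oxymethyl]-2,4-bis(methoxymethoxy)benzoate, via aldol adduct 16 (not isolated)
Conditions: Cs2CO3 (3 equiv), i-PrOH–CH2Cl2, 0 °C to rt; then AcOH, rt
Reagents that add atoms: none
Why: Carbonate deprotonates only the doubly activated methylene groups of 15, and of the resulting enolates only the one at chain C2 (alpha to the ester) can reach a ketone through a six-membered transition state, so the C2–C7 bond, which is the ring A C1–C6 bond, forms in a 6-(enolendo)-exo-trig aldol closure to give 16. E1cB loss of water from 16 and enolization of the chain C3 and C5 carbonyls then give the aromatic 2,4-dihydroxy-6-methylbenzoate, and the mild acid quench completes the dehydration. The closest known reaction type is the biomimetic aldol cyclization and dehydration of 3,5,7-trioxoalkanoate esters to resorcylate esters under carbonate or buffer. The two stereocentres of 16 vanish on aromatization, so no stereocontrol is needed. The selectivity required is aldol closure over the two closures onto the ester carbonyl (Claisen attack by chain C6 and lactonization by the C5 enol oxygen); it is secured because the methyl ketone is the better electrophile, because the ester carbonyl is deactivated whenever chain C2 is enolized, and because both competing paths must expel an alkoxide while the aldol path is driven on by aromatization. The terminal methyl group (chain C8) is not acidic enough for carbonate, which rules out the other aldol closure onto C3. The tert-butyl ester, the methoxymethyl ethers and the benzylic ester are inert to carbonate, and the hindered ring A ester bond is in place before the ring exists.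

**Step 8**
Reactants: 17 tert-butyl 6-[(2,4-dihydroxy-6-methylbenzoyl)oxymethyl]-2,4-bis(methoxymethoxy)benzoate
Product: 18 tert-butyl 6-[(2,4-dihydroxy-6-methylbenzoyl)oxymethyl]-2,4-dihydroxybenzoate
Conditions: HCl (about 1 M in MeOH), THF, 0 °C to rt
Reagents that add atoms: none
Why: Acid-catalysed acetal exchange passes the CH2 group of each methoxymethyl ether to methanol. Dilute methanolic HCl at room temperature should be too weak to ionize the tert-butyl ester, and the di-ortho-substituted ring A ester resists methanolysis.

**Step 9**
Reactants: 18 tert-butyl 6-[(2,4-dihydroxy-6-methylbenzoyl)oxymethyl]-2,4-dihydroxybenzoate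
Product: 19 tert-butyl 3-formyl-6-[(3-formyl-2,4-dihydroxy-6-methylbenzoyl)oxymethyl]-2,4-dihydroxybenzoate (barbatolic acid tert-butyl ester)
Conditions: MgCl2 (6 equiv), Et3N (12 equiv), (CH2O)n (12 equiv), THF, reflux; 1 M HCl work-up
Reagents that add atoms: paraformaldehyde (as formaldehyde), C=O
Why: Casnati–Skattebøl ortho-formylation: each magnesium phenoxide delivers coordinated formaldehyde to its ortho carbon, and a second formaldehyde oxidizes the resulting benzylic alkoxide to the aldehyde by hydride transfer. C3 of each ring lies between two phenoxide oxygens and is the carbon activated by the hydrogen-bond-fixed salicylate, while C5 is flanked by the C6 substituent, so both formyl groups should enter at C3. After the first entry each ring is deactivated towards a second.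

**Step 10**
Reactants: 19 barbatolic acid tert-butyl ester
Product: 20 barbatolic acid
Conditions: CF3CO2H–CH2Cl2 (1:4), 0 °C to rt
Reagents that add atoms: none
Why: Acidolysis of the tert-butyl ester by alkyl–oxygen cleavage, the tert-butyl cation leaving as isobutene. The benzylic ester should not ionize because its CH2 group is meta to both ring B hydroxyls and para to the formyl group. Aldehydes and phenols are stable to the acid.

## Compound list

1 | 2,2,6-trimethyl-4H-1,3-dioxin-4-one | CC1=CC(=O)OC(C)(C)O1 | starting material
2 | acetyl chloride | CC(=O)Cl | starting material
3 | lithium dienolate of 1 (lithium 2,2-dimethyl-6-methylidene-6H-1,3-dioxin-4-olate) | C=C1C=C(O[Li])OC(C)(C)O1 | intermediate (not isolated)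
4 | 2,2-dimethyl-6-(2-oxopropyl)-4H-1,3-dioxin-4-one | CC(=O)CC1=CC(=O)OC(C)(C)O1 | intermediate
5 | N-methoxy-N-methylacetamide | CC(=O)N(C)OC | starting material
6 | dilithium dianion of 4 (bis-enolate) | C=C(O[Li])C=C1C=C(O[Li])OC(C)(C)O1 | intermediate (not isolated)
7 | 6-(2,4-dioxopentyl)-2,2-dimethyl-4H-1,3-dioxin-4-one | CC(=O)CC(=O)CC1=CC(=O)OC(C)(C)O1 | intermediate
8 | orsellinic acid (2,4-dihydroxy-6-methylbenzoic acid) | Cc1cc(O)cc(O)c1C(=O)O | starting material
9 | tert-butyl 2,4-dihydroxy-6-methylbenzoate | Cc1cc(O)cc(O)c1C(=O)OC(C)(C)C | intermediate
10 | tert-butyl 2,4-bis(methoxymethoxy)-6-methylbenzoate | Cc1cc(OCOC)cc(OCOC)c1C(=O)OC(C)(C)C | intermediate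
11 | tert-butyl 6-(lithiomethyl)-2,4-bis(methoxymethoxy)benzoate | [Li]Cc1cc(OCOC)cc(OCOC)c1C(=O)OC(C)(C)C | intermediate (not isolated)
12 | tert-butyl 6-[(dimethoxyboranyl)methyl]-2,4-bis(methoxymethoxy)benzoate | COB(OC)Cc1cc(OCOC)cc(OCOC)c1C(=O)OC(C)(C)C | intermediate (not isolated)
13 | tert-butyl 6-(hydroxymethyl)-2,4-bis(methoxymethoxy)benzoate | OCc1cc(OCOC)cc(OCOC)c1C(=O)OC(C)(C)C | intermediate
14 | 3,5,7-trioxooct-1-en-1-one (acylketene) | CC(=O)CC(=O)CC(=O)C=C=O | intermediate (not isolated)
15 | tert-butyl 2,4-bis(methoxymethoxy)-6-[(3,5,7-trioxooctanoyl)oxymethyl]benzoate | CC(=O)CC(=O)CC(=O)CC(=O)OCc1cc(OCOC)cc(OCOC)c1C(=O)OC(C)(C)C | intermediate (key-step precursor, used crude)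
16 | tert-butyl 6-{[(2-hydroxy-2-methyl-4,6-dioxocyclohexane-1-carbonyl)oxy]methyl}-2,4-bis(methoxymethoxy)benzoate (mixture of stereoisomers) | CC1(O)CC(=O)CC(=O)C1C(=O)OCc1cc(OCOC)cc(OCOC)c1C(=O)OC(C)(C)C | intermediate (not isolated)
17 | tert-butyl 6-[(2,4-dihydroxy-6-methylbenzoyl)oxymethyl]-2,4-bis(methoxymethoxy)benzoate | Cc1cc(O)cc(O)c1C(=O)OCc1cc(OCOC)cc(OCOC)c1C(=O)OC(C)(C)C | intermediate (key-step product)
18 | tert-butyl 6-[(2,4-dihydroxy-6-methylbenzoyl)oxymethyl]-2,4-dihydroxybenzoate | Cc1cc(O)cc(O)c1C(=O)OCc1cc(O)cc(O)c1C(=O)OC(C)(C)C | intermediate
19 | tert-butyl 3-formyl-6-[(3-formyl-2,4-dihydroxy-6-methylbenzoyl)oxymethyl]-2,4-dihydroxybenzoate | Cc1cc(O)c(C=O)c(O)c1C(=O)OCc1cc(O)c(C=O)c(O)c1C(=O)OC(C)(C)C | intermediate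
20 | barbatolic acid, 3-formyl-6-[(3-formyl-2,4-dihydroxy-6-methylbenzoyl)oxymethyl]-2,4-dihydroxybenzoic acid | Cc1cc(O)c(C=O)c(O)c1C(=O)OCc1cc(O)c(C=O)c(O)c1C(=O)O | target

## Step count and least certain steps

Total: 10 steps. Longest linear sequence: 8 steps (steps 3, 4, 5, 6, 7, 8, 9 and 10, from orsellinic acid 8). The dioxinone branch (steps 1 and 2) joins at step 6.

**Step 7 (key step).** The polyanion of 15 may close onto the ester carbonyl instead of the C7 ketone, either by Claisen attack from chain C6 or by lactonization through the C5 enol oxygen. Both paths expel the ring B alkoxide, which is then lost by lactonization. All three closures are six-membered and their partition depends on counter-ion and medium. Dehydration of 16 may also stall under the mild acid that the methoxymethyl ethers allow. Fallback, from 13 back to the route at 17: Mitsunobu esterification of 13 with orsellinic acid 8 (PPh3, diisopropyl azodicarboxylate, THF, 0 °C to rt). The carboxyl group of 8 is far more acidic than its phenols and attacks the activated CH2 group in an SN2 step, so the hindered carbonyl is never attacked. No new compound is made on this path (entry F0).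

**Step 5.** During oxidation or isolation the new benzylic oxygen may attack the neighbouring tert-butyl ester and close the five-membered lactone with loss of tert-butanol. The delocalized anion 11 may also be borylated on oxygen or condense with unreacted 10. Fallback, from 4 back to the route at 13: ring B is built with its benzylic oxygen already in place.
- Dianion 6 of 4 is acylated with 2-[(tert-butyldimethylsilyl)oxy]-N-methoxy-N-methylacetamide to give 6-{5-[(tert-butyldimethylsilyl)oxy]-2,4-dioxopentyl}-2,2-dimethyl-4H-1,3-dioxin-4-one F1.
- Heating with tert-butanol in toluene at 110 °C gives tert-butyl 8-[(tert-butyldimethylsilyl)oxy]-3,5,7-trioxooctanoate F2.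
- Cs2CO3 cyclizes and dehydrates it, as in step 7, to tert-butyl 6-{[(tert-butyldimethylsilyl)oxy]methyl}-2,4-dihydroxybenzoate F3.
- NaH and chloromethyl methyl ether give tert-butyl 6-{[(tert-butyldimethylsilyl)oxy]methyl}-2,4-bis(methoxymethoxy)benzoate F4.
- HF·pyridine in THF removes the silyl group without generating an alkoxide and returns 13.

**Step 9.** The two rings may react at unequal rates, and over-formylation at C5 or attack at C5 in place of C3 may give a mixture of mono-, di- and triformyl products that is hard to separate. Four phenoxides compete for magnesium, and the two rings carry different esters. Fallback, from 17 back to the route at 19: the rings are formylated one at a time.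
- MgCl2, Et3N and paraformaldehyde act on 17, in which only ring A has free phenols, to give tert-butyl 6-[(3-formyl-2,4-dihydroxy-6-methylbenzoyl)oxymethyl]-2,4-bis(methoxymethoxy)benzoate F5.
- Methanolic HCl frees the ring B phenols to give tert-butyl 6-[(3-formyl-2,4-dihydroxy-6-methylbenzoyl)oxymethyl]-2,4-dihydroxybenzoate F6.
- A second magnesium-mediated formylation, which now meets a ring A that is blocked at C3 and deactivated, gives 19.

**Step 2.** Proton transfer from the acylated adduct or from the product to dianion 6 may stop the acylation short, and O-acylation of the enolates may compete. The product is far more acidic than 4. Fallback, from 1 (through its dienolate 3) back to the route at 7: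
- Acylation of 3 with allyl 3-chloro-3-oxopropanoate gives allyl 4-(2,2-dimethyl-4-oxo-4H-1,3-dioxin-6-yl)-3-oxobutanoate F7.
- C-acylation with acetyl chloride 2 under MgCl2 and pyridine in CH2Cl2 gives allyl 2-acetyl-4-(2,2-dimethyl-4-oxo-4H-1,3-dioxin-6-yl)-3-oxobutanoate F8.
- Pd(PPh3)4 and morpholine remove the allyl group, and the free keto acid decarboxylates to 7.

## Further compounds

F0 | step 7 | none | none
F1 | step 5 | 6-{5-[(tert-butyldimethylsilyl)oxy]-2,4-dioxopentyl}-2,2-dimethyl-4H-1,3-dioxin-4-one | CC(C)(C)[Si](C)(C)OCC(=O)CC(=O)CC1=CC(=O)OC(C)(C)O1
F2 | step 5 | tert-butyl 8-[(tert-butyldimethylsilyl)oxy]-3,5,7-trioxooctanoate | CC(C)(C)[Si](C)(C)OCC(=O)CC(=O)CC(=O)CC(=O)OC(C)(C)C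
F3 | step 5 | tert-butyl 6-{[(tert-butyldimethylsilyl)oxy]methyl}-2,4-dihydroxybenzoate | CC(C)(C)[Si](C)(C)OCc1cc(O)cc(O)c1C(=O)OC(C)(C)C
F4 | step 5 | tert-butyl 6-{[(tert-butyldimethylsilyl)oxy]methyl}-2,4-bis(methoxymethoxy)benzoate | CC(C)(C)[Si](C)(C)OCc1cc(OCOC)cc(OCOC)c1C(=O)OC(C)(C)C
F5 | step 9 | tert-butyl 6-[(3-formyl-2,4-dihydroxy-6-methylbenzoyl)oxymethyl]-2,4-bis(methoxymethoxy)benzoate | Cc1cc(O)c(C=O)c(O)c1C(=O)OCc1cc(OCOC)cc(OCOC)c1C(=O)OC(C)(C)C
F6 | step 9 | tert-butyl 6-[(3-formyl-2,4-dihydroxy-6-methylbenzoyl)oxymethyl]-2,4-dihydroxybenzoate | Cc1cc(O)c(C=O)c(O)c1C(=O)OCc1cc(O)cc(O)c1C(=O)OC(C)(C)C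
F7 | step 2 | allyl 4-(2,2-dimethyl-4-oxo-4H-1,3-dioxin-6-yl)-3-oxobutanoate | C=CCOC(=O)CC(=O)CC1=CC(=O)OC(C)(C)O1
F8 | step 2 | allyl 2-acetyl-4-(2,2-dimethyl-4-oxo-4H-1,3-dioxin-6-yl)-3-oxobutanoate | C=CCOC(=O)C(C(C)=O)C(=O)CC1=CC(=O)OC(C)(C)O1
A1 | alternative 1 | barbatolic acid tert-butyl ester, tert-butyl 3-formyl-6-[(3-formyl-2,4-dihydroxy-6-methylbenzoyl)oxymethyl]-2,4-dihydroxybenzoate | Cc1cc(O)c(C=O)c(O)c1C(=O)OCc1cc(O)c(C=O)c(O)c1C(=O)OC(C)(C)C
A2 | alternative 1 | tert-butyl 6-[(2,4-dihydroxy-6-methylbenzoyl)oxymethyl]-2,4-dihydroxybenzoate | Cc1cc(O)cc(O)c1C(=O)OCc1cc(O)cc(O)c1C(=O)OC(C)(C)C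
A3 | alternative 2 | tert-butyl 6-{[3-formyl-2,4-bis(methoxymethoxy)-6-methylbenzoyl]oxymethyl}-2,4-bis(methoxymethoxy)benzoate | Cc1cc(OCOC)c(C=O)c(OCOC)c1C(=O)OCc1cc(OCOC)cc(OCOC)c1C(=O)OC(C)(C)C
A4 | alternative 2 | 3-iodo-2,6-bis(methoxymethoxy)-4-methylbenzaldehyde | Cc1cc(OCOC)c(C=O)c(OCOC)c1I
A5 | alternative 3 | tert-butyl 6-{[3-formyl-2,4-bis(methoxymethoxy)-6-methylbenzoyl]oxymethyl}-2,4-dihydroxybenzoate | Cc1cc(OCOC)c(C=O)c(OCOC)c1C(=O)OCc1cc(O)cc(O)c1C(=O)OC(C)(C)C
A6 | alternative 3 | tert-butyl 4-{[3-formyl-2,4-bis(methoxymethoxy)-6-methylbenzoyl]oxy}but-2-ynoate | Cc1cc(OCOC)c(C=O)c(OCOC)c1C(=O)OCC#CC(=O)OC(C)(C)C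
A7 | alternative 3 | 1-methoxy-1,3-bis(trimethylsilyloxy)buta-1,3-diene | COC(O[Si](C)(C)C)=CC(=C)O[Si](C)(C)C
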